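**Plan**
Retrosynthesis: cut C2'–C3' (B-alkyl Suzuki–Miyaura) into (2R)-2-vinylchroman 11 and (E)-vinyl iodide 19; then cut O1–C2 of the dihydropyran ring; then C5'–C6' of the side chain.
Enabling feature: C2 carries CH3 and the C1'–C2' unit, so C2/C1'/C2' can act as an η3-allyl ligand on palladium. The phenolic O1 on C8a, held by the C3–C4 bridge from C4a, closes the six-membered ring O1/C2/C3/C4/C4a/C8a at the inner allyl terminus.
Forward, chroman: methylhydroquinone → Z-allylic carbonate 10 → pyran ring closure (sets C2, leaves a vinyl handle) → hydroboration and coupling with 19 → desilylation.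
Forward, side chain: geraniol → Sharpless epoxide → propargylation at C6' → epoxide hydrolysis → alkyne carboalumination and iodination.
Stereochemistry: C2 from the chiral diphosphine on palladium (2R in 11 equals 2S in the target; only the descriptor changes). C7' and C8' come from the tartrate-controlled epoxidation and inversion at C8' on hydrolysis. The E C3'=C4' bond comes from syn-carboalumination.

Key step: step 7

Assumption: with the (Z)-carbonate the (1S,2S)-ligand is taken to give (2R)-11; should the sense of induction prove opposite, the (1R,2R)-ligand is used and nothing else changes.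

**Route**

Step 1
Reactants: 1 2-methylbenzene-1,4-diol
Product: 2 2-methyl-4-[(triisopropylsilyl)oxy]phenol
Conditions: TIPSCl (1.0 equiv), imidazole, DMF, 0 °C
Reagents that add atoms: triisopropylsilyl chloride CC(C)[Si](Cl)(C(C)C)C(C)C
Why: Regioselective phenol silylation: the bulky chlorosilane should react at the unhindered 4-OH, the 1-OH being flanked by the methyl group.

Step 2
Reactants: 2 2-methyl-4-[(triisopropylsilyl)oxy]phenol
Product: 3 2-hydroxy-3-methyl-5-[(triisopropylsilyl)oxy]benzaldehyde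
Conditions: MgCl2, Et3N, (CH2O)n, THF, reflux
Reagents that add atoms: paraformaldehyde (as formaldehyde) C=O
Why: Magnesium-phenoxide-directed ortho-formylation (Casnati–Skattebøl) should place the formyl group at the only free position ortho to the free hydroxyl.

Step 3
Reactants: 3 2-hydroxy-3-methyl-5-[(triisopropylsilyl)oxy]benzaldehyde
Product: 4 2-ethenyl-6-methyl-4-[(triisopropylsilyl)oxy]phenol
Conditions: Ph3PCH3Br (2.5 equiv), KOtBu (2.5 equiv), THF, 0 °C → rt
Reagents that add atoms: methyltriphenylphosphonium bromide C[P+](c1ccccc1)(c1ccccc1)c1ccccc1.[Br-]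
Why: Wittig methylenation with excess ylide (one equivalent is spent on the phenol) should convert the salicylaldehyde into the 2-vinylphenol.

Step 4
Reactants: 5 but-2-yn-1-ol
Product: 7 (2Z)-3-iodobut-2-en-1-ol, via cyclic alkenylaluminate 6 (not isolated)
Conditions: NaAlH2(OCH2CH2OMe)2 (1.1 equiv), THF, 0 °C → rt; then I2, −78 → 0 °C
Reagents that add atoms: iodine II
Why: Hydroxyl-directed trans-hydroalumination of the propargylic alcohol puts aluminium on C3 inside a five-membered aluminate, and iodinolysis with retention should give the Z-iodide only.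

Step 5
Reactants: 4 2-ethenyl-6-methyl-4-[(triisopropylsilyl)oxy]phenol; 7 (2Z)-3-iodobut-2-en-1-ol
Product: 9 (2Z)-5-{2-hydroxy-3-methyl-5-[(triisopropylsilyl)oxy]phenyl}-3-methylpent-2-en-1-ol, via O-borylated alkylborane 8 (not isolated)
Conditions: 9-BBN (2.4 equiv), THF, 0 °C → rt; then 7, Pd(dppf)Cl2 (5 mol %), aq. K3PO4, THF/DMF, 45 °C
Reagents that add atoms: none
Why: Anti-Markovnikov hydroboration of the styrene (the phenol is borylated at oxygen in passing) followed by B-alkyl Suzuki–Miyaura coupling, which retains the iodide geometry, should give the Z-trisubstituted allylic alcohol.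

Step 6
Reactants: 9 (2Z)-5-{2-hydroxy-3-methyl-5-[(triisopropylsilyl)oxy]phenyl}-3-methylpent-2-en-1-ol
Product: 10 methyl (2Z)-5-{2-hydroxy-3-methyl-5-[(triisopropylsilyl)oxy]phenyl}-3-methylpent-2-en-1-yl carbonate
Conditions: ClCO2Me (1.1 equiv), pyridine, CH2Cl2, −20 → 0 °C
Reagents that add atoms: methyl chloroformate COC(=O)Cl
Why: Chemoselective carbonate formation: one equivalent of chloroformate should acylate the primary allylic alcohol in preference to the hindered 2,6-dialkylphenol.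

Step 7
Reactants: 10 methyl (2Z)-5-{2-hydroxy-3-methyl-5-[(triisopropylsilyl)oxy]phenyl}-3-methylpent-2-en-1-yl carbonate
Product: 11 {[(2R)-2-ethenyl-2,8-dimethyl-3,4-dihydro-2H-chromen-6-yl]oxy}triisopropylsilane
Conditions: Pd2(dba)3·CHCl3 (2 mol %), (1S,2S)-N,N'-bis[2-(diphenylphosphino)benzoyl]cyclohexane-1,2-diamine (6 mol %), AcOH (1 equiv), CH2Cl2, rt
Reagents that add atoms: none
Why: Zerovalent palladium ionises the allylic carbonate (loss of CO2 and methoxide) to a cationic η3-allyl complex of divalent palladium spanning C2, C1' and C2', and the phenolic oxygen attacks the substituted terminus C2 on the face opposite to the metal. The closest known reaction type is the intramolecular asymmetric Tsuji–Trost O-allylation of phenols carrying a trisubstituted allylic carbonate, which gives 2-methyl-2-vinylchromans. The dihydropyran ring closes in the 6-exo-trig mode (inner allyl terminus attacked, vinyl group left outside the ring), whereas attack at C2' would require an eight-membered ring. C2, the only new stereocentre, is under catalyst control: the chiral pocket of the twofold-symmetric diphosphine decides which diastereomeric allyl complex cyclises, and acetic acid keeps the phenoxide concentration low so that η3–η1–η3 interconversion stays faster than ring closure (Curtin–Hammett conditions). The step needs O- over C-alkylation, branched over linear attack and high enantioselectivity, which the tether length, the geometrically pure Z-alkene and the buffered medium should secure. The silyl ether keeps the second phenolic oxygen out of the reaction.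

Step 8
Reactants: 12 geraniol, (2E)-3,7-dimethylocta-2,6-dien-1-ol
Product: 13 [(2S,3S)-3-methyl-3-(4-methylpent-3-en-1-yl)oxiran-2-yl]methanol
Conditions: Ti(OiPr)4 (5 mol %), L-(+)-diethyl tartrate (7 mol %), t-BuOOH, 4 Å MS, CH2Cl2, −20 °C
Reagents that add atoms: tert-butyl hydroperoxide CC(C)(C)OO
Why: Sharpless asymmetric epoxidation with the L-(+)-tartrate should epoxidise only the allylic 2,3-alkene and give the (2S,3S)-epoxide, the 6,7-alkene having no directing hydroxyl.

Step 9
Reactants: 13 [(2S,3S)-3-methyl-3-(4-methylpent-3-en-1-yl)oxiran-2-yl]methanol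
Product: 15 trimethyl{4-[(2S,3S)-3-methyl-3-(4-methylpent-3-en-1-yl)oxiran-2-yl]but-1-yn-1-yl}silane, via epoxy triflate 14 (not isolated)
Conditions: Tf2O, 2,6-lutidine, CH2Cl2, −78 °C, cold aq. work-up; then TMSC≡CCH2Li (from TMSC≡CCH3, n-BuLi), THF, −78 → −40 °C
Reagents that add atoms: 1-(trimethylsilyl)propyne CC#C[Si](C)(C)C (used as its 3-lithio derivative)
Why: SN2 alkylation of lithiated 1-silylpropyne at its CH2 terminus by the primary triflate should be fast at −78 °C, where the hindered trisubstituted epoxide is not attacked.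

Step 10
Reactants: 15 trimethyl{4-[(2S,3S)-3-methyl-3-(4-methylpent-3-en-1-yl)oxiran-2-yl]but-1-yn-1-yl}silane
Product: 16 (5S,6R)-6,10-dimethyl-1-(trimethylsilyl)undec-9-en-1-yne-5,6-diol
Conditions: HClO4 (cat., 3% aq.), THF/H2O, 0 °C
Reagents that add atoms: water O
Why: Acid-catalysed epoxide hydrolysis should proceed by attack of water at the tertiary carbon C8' with inversion while the C7'–O bond stays intact, so the trans-epoxide gives the (7'S,8'R)-diol (net anti-dihydroxylation of the E-alkene).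

Step 11
Reactants: 16 (5S,6R)-6,10-dimethyl-1-(trimethylsilyl)undec-9-en-1-yne-5,6-diol
Product: 17 (5S,6R)-6,10-dimethylundec-9-en-1-yne-5,6-diol
Conditions: K2CO3, MeOH, rt
Reagents that add atoms: none
Why: Base-catalysed methanolysis of the alkynyl C–Si bond (protodesilylation) should free the terminal alkyne without touching the diol.

Step 12
Reactants: 17 (5S,6R)-6,10-dimethylundec-9-en-1-yne-5,6-diol
Product: 19 (1E,5S,6R)-1-iodo-2,6,10-trimethylundeca-1,9-diene-5,6-diol, via alkenylalane 18 (not isolated)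
Conditions: Me3Al (5 equiv), Cp2ZrCl2 (0.3 equiv), CH2Cl2, 0 °C → rt; then I2, THF, −30 → 0 °C; aq. Na2S2O3/NaHCO3
Reagents that add atoms: trimethylaluminium C[Al](C)C; iodine II
Why: Zirconium-catalysed syn-carboalumination of the terminal alkyne (Negishi carboalumination, the diol carried as its aluminium alkoxide) puts methyl on C4' and aluminium on C3', and iodinolysis with retention should give the E-iodide.

Step 13
Reactants: 11 {[(2R)-2-ethenyl-2,8-dimethyl-3,4-dihydro-2H-chromen-6-yl]oxy}triisopropylsilane; 19 (1E,5S,6R)-1-iodo-2,6,10-trimethylundeca-1,9-diene-5,6-diol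
Product: 21 (3E,7S,8R)-1-{(2S)-2,8-dimethyl-6-[(triisopropylsilyl)oxy]-3,4-dihydro-2H-chromen-2-yl}-4,8,12-trimethyltrideca-3,11-diene-7,8-diol, via alkyl-9-BBN borane 20 (not isolated)
Conditions: 9-BBN (1.5 equiv), THF, rt; then 19, Pd(dppf)Cl2 (5 mol %), AsPh3, aq. K3PO4, DMF/THF, rt
Reagents that add atoms: none
Why: Terminal hydroboration of the vinyl group and B-alkyl Suzuki–Miyaura coupling with retention of the iodide geometry should join C2' to C3', the allylic aryl ether being consumed before palladium is added.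

Step 14
Reactants: 21 (3E,7S,8R)-1-{(2S)-2,8-dimethyl-6-[(triisopropylsilyl)oxy]-3,4-dihydro-2H-chromen-2-yl}-4,8,12-trimethyltrideca-3,11-diene-7,8-diol
Product: 22 (2S)-2-[(3E,7S,8R)-7,8-dihydroxy-4,8,12-trimethyltrideca-3,11-dien-1-yl]-2,8-dimethyl-3,4-dihydro-2H-chromen-6-ol
Conditions: Bu4NF, AcOH, THF, 0 °C, argon
Reagents that add atoms: none
Why: Fluoride-induced desilylation of the aryl silyl ether, buffered with acetic acid and run under argon to protect the electron-rich chromanol from oxidation, should give the target.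

**Compound list**
1 | 2-methylbenzene-1,4-diol | Cc1cc(O)ccc1O | starting material
2 | 2-methyl-4-[(triisopropylsilyl)oxy]phenol | Cc1cc(O[Si](C(C)C)(C(C)C)C(C)C)ccc1O | intermediate
3 | 2-hydroxy-3-methyl-5-[(triisopropylsilyl)oxy]benzaldehyde | Cc1cc(O[Si](C(C)C)(C(C)C)C(C)C)cc(C=O)c1O | intermediate
4 | 2-ethenyl-6-methyl-4-[(triisopropylsilyl)oxy]phenol | Cc1cc(O[Si](C(C)C)(C(C)C)C(C)C)cc(C=C)c1O | intermediate
5 | but-2-yn-1-ol | CC#CCO | starting material
6 | sodium 2,2-bis(2-methoxyethoxy)-3-methyl-2,5-dihydro-1,2-oxaaluminol-2-uide (cyclic alkenylaluminate) | [Na+].COCCO[Al-]1(OCCOC)OCC=C1C | intermediate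
7 | (2Z)-3-iodobut-2-en-1-ol | C/C(I)=C/CO | intermediate
8 | 9-{2-[2-(9-borabicyclo[3.3.1]nonan-9-yloxy)-3-methyl-5-[(triisopropylsilyl)oxy]phenyl]ethyl}-9-borabicyclo[3.3.1]nonane | Cc1cc(O[Si](C(C)C)(C(C)C)C(C)C)cc(CCB2C3CCCC2CCC3)c1OB4C5CCCC4CCC5 | intermediate
9 | (2Z)-5-{2-hydroxy-3-methyl-5-[(triisopropylsilyl)oxy]phenyl}-3-methylpent-2-en-1-ol | Cc1cc(O[Si](C(C)C)(C(C)C)C(C)C)cc(CC/C(C)=C\CO)c1O | intermediate
10 | methyl (2Z)-5-{2-hydroxy-3-methyl-5-[(triisopropylsilyl)oxy]phenyl}-3-methylpent-2-en-1-yl carbonate | Cc1cc(O[Si](C(C)C)(C(C)C)C(C)C)cc(CC/C(C)=C\COC(=O)OC)c1O | intermediate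
11 | {[(2R)-2-ethenyl-2,8-dimethyl-3,4-dihydro-2H-chromen-6-yl]oxy}triisopropylsilane | C=C[C@@]1(C)CCc2cc(O[Si](C(C)C)(C(C)C)C(C)C)cc(C)c2O1 | intermediate
12 | geraniol, (2E)-3,7-dimethylocta-2,6-dien-1-ol | CC(C)=CCC/C(C)=C/CO | starting material
13 | [(2S,3S)-3-methyl-3-(4-methylpent-3-en-1-yl)oxiran-2-yl]methanol | CC(C)=CCC[C@]1(C)O[C@H]1CO | intermediate
14 | [(2S,3S)-3-methyl-3-(4-methylpent-3-en-1-yl)oxiran-2-yl]methyl trifluoromethanesulfonate | CC(C)=CCC[C@]1(C)O[C@H]1COS(=O)(=O)C(F)(F)F | intermediate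
15 | trimethyl{4-[(2S,3S)-3-methyl-3-(4-methylpent-3-en-1-yl)oxiran-2-yl]but-1-yn-1-yl}silane | CC(C)=CCC[C@]1(C)O[C@H]1CCC#C[Si](C)(C)C | intermediate
16 | (5S,6R)-6,10-dimethyl-1-(trimethylsilyl)undec-9-en-1-yne-5,6-diol | CC(C)=CCC[C@@](C)(O)[C@@H](O)CCC#C[Si](C)(C)C | intermediate
17 | (5S,6R)-6,10-dimethylundec-9-en-1-yne-5,6-diol | CC(C)=CCC[C@@](C)(O)[C@@H](O)CCC#C | intermediate
18 | (4S,5R)-4-[(3E)-4-(dimethylalumanyl)-3-methylbut-3-en-1-yl]-2,5-dimethyl-5-(4-methylpent-3-en-1-yl)-1,3,2-dioxalumolane | CC(C)=CCC[C@@]1(C)O[Al](C)O[C@H]1CC/C(C)=C/[Al](C)C | intermediate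
19 | (1E,5S,6R)-1-iodo-2,6,10-trimethylundeca-1,9-diene-5,6-diol | CC(C)=CCC[C@@](C)(O)[C@@H](O)CC/C(C)=C/I | intermediate
20 | 9-(2-{(2S)-2,8-dimethyl-6-[(triisopropylsilyl)oxy]-3,4-dihydro-2H-chromen-2-yl}ethyl)-9-borabicyclo[3.3.1]nonane | C1CC2CCCC(C1)B2CC[C@@]1(C)CCc2cc(O[Si](C(C)C)(C(C)C)C(C)C)cc(C)c2O1 | intermediate
21 | (3E,7S,8R)-1-{(2S)-2,8-dimethyl-6-[(triisopropylsilyl)oxy]-3,4-dihydro-2H-chromen-2-yl}-4,8,12-trimethyltrideca-3,11-diene-7,8-diol | CC(C)=CCC[C@@](C)(O)[C@@H](O)CC/C(C)=C/CC[C@@]1(C)CCc2cc(O[Si](C(C)C)(C(C)C)C(C)C)cc(C)c2O1 | intermediate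
22 | (2S)-2-[(3E,7S,8R)-7,8-dihydroxy-4,8,12-trimethyltrideca-3,11-dien-1-yl]-2,8-dimethyl-3,4-dihydro-2H-chromen-6-ol | CC(C)=CCC[C@@](C)(O)[C@@H](O)CC/C(C)=C/CC[C@@]1(C)CCc2cc(O)cc(C)c2O1 | target

**Count and risks**
Total step count: 14. Longest linear sequence: 8 steps (steps 1, 2, 3, 5, 6, 7, 13, 14); the side-chain branch (steps 8 to 12) has 5 steps before the union.

Step 7. The risk is low enantioselectivity, if ring closure outruns the equilibration of the diastereomeric allyl complexes, or the wrong sense with either ligand antipode. The fallback makes the same O1–C2 bond by a stereospecific, substrate-controlled epoxide opening. It sets out from allylic alcohol 9. Sharpless asymmetric epoxidation with D-(−)-diethyl tartrate (Ti(OiPr)4, t-BuOOH, CH2Cl2, −20 °C) should give 2-{2-[(2S,3R)-3-(hydroxymethyl)-2-methyloxiran-2-yl]ethyl}-6-methyl-4-[(triisopropylsilyl)oxy]phenol F1. Camphorsulfonic acid (cat.) in CH2Cl2 should let the phenol open the epoxide at its tertiary carbon with inversion in a 6-exo closure, giving (1R)-1-{(2R)-2,8-dimethyl-6-[(triisopropylsilyl)oxy]-3,4-dihydro-2H-chromen-2-yl}ethane-1,2-diol F2. Deoxygenation of the vicinal diol to the alkene (PPh3, I2, imidazole, toluene, 80 °C; Garegg–Samuelsson olefination) comes back to the route at 11.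

Step 10. The risk is partial loss of configuration at the tertiary carbon through a carbocation, or competing attack of water at C7', either of which erodes diastereomeric or enantiomeric purity. The fallback delivers the tertiary oxygen intramolecularly and also avoids the triflate displacement of step 9. It sets out from epoxy alcohol 13. Boc2O and DMAP should give tert-butyl [(2S,3S)-3-methyl-3-(4-methylpent-3-en-1-yl)oxiran-2-yl]methyl carbonate F3. BF3·OEt2 in CH2Cl2 at −40 °C should make the carbonate carbonyl attack the tertiary epoxide carbon with inversion, losing isobutene and giving (4R,5S)-5-hydroxy-4-methyl-4-(4-methylpent-3-en-1-yl)-1,3-dioxan-2-one F4. K2CO3 in MeOH should release (2S,3R)-3,7-dimethyloct-6-ene-1,2,3-triol F5. TsCl, Et3N and Bu2SnO (cat.) should sulfonylate the primary hydroxyl to (2S,3R)-2,3-dihydroxy-3,7-dimethyloct-6-en-1-yl 4-methylbenzenesulfonate F6. K2CO3 in MeOH should close (2R)-6-methyl-2-[(2S)-oxiran-2-yl]hept-5-en-2-ol F7 with retention at C7'. Opening of this terminal epoxide at its CH2 carbon by 3-lithio-1-(trimethylsilyl)propyne (2.5 equiv, THF/DMPU, −20 °C → rt) comes back to the route at 16.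

Step 13. The risk is slow transmetalation of the hindered borane next to the quaternary carbon, with protodeboronation or reduction of the iodide taking over, possibly aggravated by the free diol. The fallback changes the nucleophile to an organozinc (Negishi coupling). It sets out from 11 and 19. Hydroboration and oxidation of 11 (9-BBN; then NaOH, H2O2) should give 2-{(2R)-2,8-dimethyl-6-[(triisopropylsilyl)oxy]-3,4-dihydro-2H-chromen-2-yl}ethan-1-ol F8. PPh3, I2 and imidazole should give {[(2R)-2-(2-iodoethyl)-2,8-dimethyl-3,4-dihydro-2H-chromen-6-yl]oxy}triisopropylsilane F9. Zinc dust with LiCl in THF should give (2-{(2R)-2,8-dimethyl-6-[(triisopropylsilyl)oxy]-3,4-dihydro-2H-chromen-2-yl}ethyl)zinc iodide F10. Diol 19 is protected with 2,2-dimethoxypropane and pyridinium p-toluenesulfonate as (4S,5R)-4-[(3E)-4-iodo-3-methylbut-3-en-1-yl]-2,2,5-trimethyl-5-(4-methylpent-3-en-1-yl)-1,3-dioxolane F11. Coupling of F10 with F11 (Pd(PPh3)4, THF, rt) should give {[(2S)-2,8-dimethyl-2-{(3E)-4-methyl-6-[(4S,5R)-2,2,5-trimethyl-5-(4-methylpent-3-en-1-yl)-1,3-dioxolan-4-yl]hex-3-en-1-yl}-3,4-dihydro-2H-chromen-6-yl]oxy}triisopropylsilane F12. Removal of the acetonide with 80% aq. AcOH comes back to the route at 21.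

**Further compounds**
F1 | step 7 | 2-{2-[(2S,3R)-3-(hydroxymethyl)-2-methyloxiran-2-yl]ethyl}-6-methyl-4-[(triisopropylsilyl)oxy]phenol | Cc1cc(O[Si](C(C)C)(C(C)C)C(C)C)cc(CC[C@]2(C)O[C@@H]2CO)c1O
F2 | step 7 | (1R)-1-{(2R)-2,8-dimethyl-6-[(triisopropylsilyl)oxy]-3,4-dihydro-2H-chromen-2-yl}ethane-1,2-diol | OC[C@@H](O)[C@@]1(C)CCc2cc(O[Si](C(C)C)(C(C)C)C(C)C)cc(C)c2O1
F3 | step 10 | tert-butyl [(2S,3S)-3-methyl-3-(4-methylpent-3-en-1-yl)oxiran-2-yl]methyl carbonate | CC(C)=CCC[C@]1(C)O[C@H]1COC(=O)OC(C)(C)C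
F4 | step 10 | (4R,5S)-5-hydroxy-4-methyl-4-(4-methylpent-3-en-1-yl)-1,3-dioxan-2-one | CC(C)=CCC[C@@]1(C)OC(=O)OC[C@@H]1O
F5 | step 10 | (2S,3R)-3,7-dimethyloct-6-ene-1,2,3-triol | CC(C)=CCC[C@@](C)(O)[C@@H](O)CO
F6 | step 10 | (2S,3R)-2,3-dihydroxy-3,7-dimethyloct-6-en-1-yl 4-methylbenzenesulfonate | CC(C)=CCC[C@@](C)(O)[C@@H](O)COS(=O)(=O)c1ccc(C)cc1
F7 | step 10 | (2R)-6-methyl-2-[(2S)-oxiran-2-yl]hept-5-en-2-ol | CC(C)=CCC[C@@](C)(O)[C@@H]1CO1
F8 | step 13 | 2-{(2R)-2,8-dimethyl-6-[(triisopropylsilyl)oxy]-3,4-dihydro-2H-chromen-2-yl}ethan-1-ol | OCC[C@@]1(C)CCc2cc(O[Si](C(C)C)(C(C)C)C(C)C)cc(C)c2O1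
F9 | step 13 | {[(2R)-2-(2-iodoethyl)-2,8-dimethyl-3,4-dihydro-2H-chromen-6-yl]oxy}triisopropylsilane | ICC[C@@]1(C)CCc2cc(O[Si](C(C)C)(C(C)C)C(C)C)cc(C)c2O1
F10 | step 13 | (2-{(2R)-2,8-dimethyl-6-[(triisopropylsilyl)oxy]-3,4-dihydro-2H-chromen-2-yl}ethyl)zinc iodide | I[Zn]CC[C@@]1(C)CCc2cc(O[Si](C(C)C)(C(C)C)C(C)C)cc(C)c2O1
F11 | step 13 | (4S,5R)-4-[(3E)-4-iodo-3-methylbut-3-en-1-yl]-2,2,5-trimethyl-5-(4-methylpent-3-en-1-yl)-1,3-dioxolane | CC(C)=CCC[C@@]1(C)OC(C)(C)O[C@H]1CC/C(C)=C/I
F12 | step 13 | {[(2S)-2,8-dimethyl-2-{(3E)-4-methyl-6-[(4S,5R)-2,2,5-trimethyl-5-(4-methylpent-3-en-1-yl)-1,3-dioxolan-4-yl]hex-3-en-1-yl}-3,4-dihydro-2H-chromen-6-yl]oxy}triisopropylsilane | CC(C)=CCC[C@@]1(C)OC(C)(C)O[C@H]1CC/C(C)=C/CC[C@@]2(C)CCc3cc(O[Si](C(C)C)(C(C)C)C(C)C)cc(C)c3O2
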